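**Retrosynthetic overview**
- Structural feature: C4a, which carries the C4 carbonyl, lies between C5 (OMe) and C8a (O1), and the oxygens on C5, C6 and C7 are contiguous. Ring A is therefore a 2,3,4-trioxygenated benzoate (carboxyl carbon on C4a) whose only free ortho carbon is C8a, and the halogen can go nowhere else.
- Last step: removal of four benzyl ethers. Before it, ring C is closed at C8a–O1 by intramolecular enolate O-arylation of a 1-(2-bromoaryl)-2-benzyloxy-1,3-diketone. Rings A and B are bought as arenes, so ring C is the only ring made.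
- The diketone is cut at C3–C4: C-acylation of the ring-B α-benzyloxyacetophenone with the ring-A 6-bromobenzoyl chloride.
- Ring A: 2,3,4-trihydroxybenzaldehyde, benzylation at O4, dimethylation, oxidative esterification, ester-directed magnesiation/bromination at the future C8a, then acid chloride.
- Ring B: Wittig reaction of 2-benzyloxy-5-bromobenzaldehyde with the ylide from methyl (R)-3-hydroxy-2-methylpropanoate (source of the S centre), diimide reduction, Br/Li exchange, Weinreb ketone synthesis.

Key step: step 17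

Remark: the 1,3-diketone of step 16 should be a keto–enol mixture and is drawn as its chelated enol, because every tautomer gives the same enolate. The alkene of step 6 is drawn as the Z isomer, and any E isomer gives the same product in step 7.

**Step 1**
Reactants: 1 methyl (R)-3-hydroxy-2-methylpropanoate
Product: 2 methyl (R)-3-(benzyloxy)-2-methylpropanoate
Conditions: BnOC(=NH)CCl3, TfOH (cat.), CH2Cl2/cyclohexane, 0 °C → rt
Reagents that add atoms: benzyl 2,2,2-trichloroacetimidate, N=C(OCc1ccccc1)C(Cl)(Cl)Cl
Why: Acid-catalysed imidate O-alkylation benzylates the primary alcohol without base, so the enolisable stereocentre bought with 1 should be neither epimerised nor lost by β-elimination.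

**Step 2**
Reactants: 2 methyl (R)-3-(benzyloxy)-2-methylpropanoate
Product: 3 (S)-3-(benzyloxy)-2-methylpropan-1-ol
Conditions: LiAlH4, THF, 0 °C; H2O quench
Reagents that add atoms: none
Why: LiAlH4 ester reduction gives the primary alcohol and leaves the benzyl ether and the stereocentre alone, the descriptor becoming S only because the CIP ranking of the two CH2O arms changes.

**Step 3**
Reactants: 3 (S)-3-(benzyloxy)-2-methylpropan-1-ol
Product: 4 (R)-1-(benzyloxy)-3-iodo-2-methylpropane
Conditions: I2, PPh3, imidazole, CH2Cl2, 0 °C → rt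
Reagents that add atoms: iodine, II
Why: Appel-type iodination replaces the primary hydroxyl by SN2 at CH2, one carbon away from the stereocentre, which therefore keeps its geometry.

**Step 4**
Reactants: 4 (R)-1-(benzyloxy)-3-iodo-2-methylpropane
Product: 5 [(R)-3-(benzyloxy)-2-methylpropyl]triphenylphosphonium iodide
Conditions: PPh3, MeCN, reflux
Reagents that add atoms: triphenylphosphine, c1ccc(cc1)P(c1ccccc1)c1ccccc1
Why: SN2 quaternisation of triphenylphosphine by the primary iodide forms the Wittig salt, with heating making up for the β-branch.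

**Step 5**
Reactants: 6 5-bromosalicylaldehyde
Product: 7 2-(benzyloxy)-5-bromobenzaldehyde
Conditions: BnBr, K2CO3, DMF, rt
Reagents that add atoms: benzyl bromide, BrCc1ccccc1
Why: Williamson ether synthesis masks the acidic phenol before strong bases are used and leaves the aldehyde and the aryl bromide intact.

**Step 6**
Reactants: 5 [(R)-3-(benzyloxy)-2-methylpropyl]triphenylphosphonium iodide; 7 2-(benzyloxy)-5-bromobenzaldehyde
Product: 9 1-(benzyloxy)-2-[(1Z,3S)-4-(benzyloxy)-3-methylbut-1-en-1-yl]-4-bromobenzene, via phosphonium ylide 8 (not isolated)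
Conditions: NaHMDS, THF, −78 → 0 °C; then 7, −78 °C → rt
Reagents that add atoms: none
Why: Wittig olefination of the non-stabilised ylide with the aromatic aldehyde builds the four-carbon side chain, mainly as the Z alkene, and the stereocentre next to the ylide carbon has no acidic hydrogen and no β-leaving group, so it should survive.

**Step 7**
Reactants: 9 1-(benzyloxy)-2-[(1Z,3S)-4-(benzyloxy)-3-methylbut-1-en-1-yl]-4-bromobenzene
Product: 10 1-(benzyloxy)-2-[(3S)-4-(benzyloxy)-3-methylbutyl]-4-bromobenzene
Conditions: TsNHNH2, NaOAc, DME/H2O, reflux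
Reagents that add atoms: none
Why: Diimide reduction transfers H2 in a concerted, metal-free step, so the aryl bromide and both benzyl ethers are kept and no alkene migration can scramble the allylic stereocentre.

**Step 8**
Reactants: 11 benzyloxyacetyl chloride
Product: 12 2-(benzyloxy)-N-methoxy-N-methylacetamide
Conditions: MeNH(OMe)·HCl, Et3N, CH2Cl2, 0 °C → rt
Reagents that add atoms: N,O-dimethylhydroxylamine hydrochloride, CNOC.Cl
Why: N-Acylation of N,O-dimethylhydroxylamine by the acid chloride gives the Weinreb amide.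

**Step 9**
Reactants: 10 1-(benzyloxy)-2-[(3S)-4-(benzyloxy)-3-methylbutyl]-4-bromobenzene; 12 2-(benzyloxy)-N-methoxy-N-methylacetamide
Product: 14 2-(benzyloxy)-1-{4-(benzyloxy)-3-[(3S)-4-(benzyloxy)-3-methylbutyl]phenyl}ethan-1-one, via aryllithium 13 (not isolated)
Conditions: n-BuLi, THF, −78 °C; then 12, −78 → 0 °C; aq NH4Cl
Reagents that add atoms: none
Why: Bromine–lithium exchange at −78 °C is much faster than benzylic deprotonation, and the Weinreb ketone synthesis stops at the α-benzyloxy ketone.

**Step 10**
Reactants: 15 2,3,4-trihydroxybenzaldehyde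
Product: 16 4-(benzyloxy)-2,3-dihydroxybenzaldehyde
Conditions: BnBr (1 equiv), NaHCO3, DMF, 40 °C
Reagents that add atoms: benzyl bromide, BrCc1ccccc1
Why: Regioselective Williamson etherification, in which the weak base ionises only the most acidic phenol (O4–H, para to the formyl group), whereas O2–H is held in a hydrogen bond to the aldehyde and O3–H is not conjugated with it.

**Step 11**
Reactants: 16 4-(benzyloxy)-2,3-dihydroxybenzaldehyde
Product: 17 4-(benzyloxy)-2,3-dimethoxybenzaldehyde
Conditions: MeI, K2CO3, DMF, rt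
Reagents that add atoms: iodomethane, CI
Why: Exhaustive Williamson O-methylation with a stronger base and excess MeI caps both remaining phenols, which become the C5 and C6 methoxy groups.

**Step 12**
Reactants: 17 4-(benzyloxy)-2,3-dimethoxybenzaldehyde
Product: 18 methyl 4-(benzyloxy)-2,3-dimethoxybenzoate
Conditions: I2, KOH, MeOH, 0 °C
Reagents that add atoms: methanol, CO
Why: Oxidative esterification, in which methanol adds to the aldehyde and hypoiodite oxidises the hemiacetal, gives in one step the ester that serves as directing group in step 13.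

**Step 13**
Reactants: 18 methyl 4-(benzyloxy)-2,3-dimethoxybenzoate
Product: 20 methyl 4-(benzyloxy)-6-bromo-2,3-dimethoxybenzoate, via arylmagnesium amide 19 (not isolated)
Conditions: TMP2Mg·2LiCl, THF, 0 °C → rt; then BrCl2CCCl2Br, −40 °C → rt; aq NH4Cl
Reagents that add atoms: 1,2-dibromo-1,1,2,2-tetrachloroethane, BrC(Cl)(Cl)C(Cl)(Cl)Br
Why: Directed ortho-metalation with a magnesium bis-amide, in which the ester carbonyl delivers the base to C6–H, the only hydrogen ortho to the carboxyl carbon, an amide base being chosen because alkyllithiums would also lithiate the benzylic OCH2, after which the arylmagnesium takes bromine from the polyhalide.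

**Step 14**
Reactants: 20 methyl 4-(benzyloxy)-6-bromo-2,3-dimethoxybenzoate
Product: 21 4-(benzyloxy)-6-bromo-2,3-dimethoxybenzoic acid
Conditions: KOH, MeOH/H2O, reflux; then aq HCl
Reagents that add atoms: potassium hydroxide, [K+].[OH-]
Why: Saponification under forcing conditions overcomes the two ortho substituents, and the electron-rich aryl bromide and the ethers are inert to hydroxide.

**Step 15**
Reactants: 21 4-(benzyloxy)-6-bromo-2,3-dimethoxybenzoic acid
Product: 22 4-(benzyloxy)-6-bromo-2,3-dimethoxybenzoyl chloride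
Conditions: (COCl)2, DMF (cat.), CH2Cl2, 0 °C → rt
Reagents that add atoms: oxalyl chloride, O=C(Cl)C(=O)Cl
Why: Acid chloride formation through the catalytic Vilsmeier-type chloroiminium salt is mild enough for the benzyl and methyl ethers, and 22 is used crude.

**Step 16**
Reactants: 14 2-(benzyloxy)-1-{4-(benzyloxy)-3-[(3S)-4-(benzyloxy)-3-methylbutyl]phenyl}ethan-1-one; 22 4-(benzyloxy)-6-bromo-2,3-dimethoxybenzoyl chloride
Product: 24 1-[4-(benzyloxy)-6-bromo-2,3-dimethoxyphenyl]-2-(benzyloxy)-3-{4-(benzyloxy)-3-[(3S)-4-(benzyloxy)-3-methylbutyl]phenyl}propane-1,3-dione (drawn as chelated enol), via bromomagnesium enolate 23 (not isolated)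
Conditions: MgBr2·OEt2, i-Pr2NEt, CH2Cl2, 0 °C → rt; cold dilute aq HCl
Reagents that add atoms: none
Why: Soft enolisation followed by crossed Claisen-type C-acylation, in which Mg(II) chelated by the carbonyl and the α-benzyloxy oxygen acidifies the CH2 enough for an amine base, the tightly O-bound enolate reacts at carbon, and the product is held as a stable magnesium diketonate, so one equivalent of 14 suffices.

**Step 17**
Reactants: 24 1-[4-(benzyloxy)-6-bromo-2,3-dimethoxyphenyl]-2-(benzyloxy)-3-{4-(benzyloxy)-3-[(3S)-4-(benzyloxy)-3-methylbutyl]phenyl}propane-1,3-dione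
Product: 26 3,7-bis(benzyloxy)-2-{4-(benzyloxy)-3-[(3S)-4-(benzyloxy)-3-methylbutyl]phenyl}-5,6-dimethoxy-4H-chromen-4-one, via caesium diketonate 25 (not isolated)
Conditions: CuI (10 mol %), 1,10-phenanthroline (20 mol %), Cs2CO3, 4 Å MS, DMF, 100 °C, Ar
Reagents that add atoms: none
Why: Cs2CO3 converts 24 into the delocalised diketonate 25, which chelates Cu(I) and so holds the metal beside the C8a–Br bond; oxidative addition gives a seven-membered aryl–Cu(III) enolate, and C–O reductive elimination releases 26 and Cu(I). The closest known reaction type is the intramolecular Ullmann-type O-arylation of 1-(2-haloaryl)-1,3-diketones to chromones and flavones, which on activated rings also runs without metal by addition–elimination at the carbon ortho to the acyl group. Ring C closes as a six-membered 4-pyranone by bonding of the enolate oxygen on C2 to C8a (formally 6-endo-trig in the addition–elimination picture, ring contraction of the cupracycle in the catalysed one). No stereocentre is formed, and the remote S centre of the side chain bears no acidic hydrogen and is not touched. The step needs O- rather than C-arylation and the C2 oxygen rather than the C4 oxygen, and the substrate secures both because C3 and the C4 oxygen could reach C8a only through four-membered rings, while the position of the bromine fixes the 5,6-dimethoxy-7-oxy pattern. Copper is used because the C6 methoxy group para to C8a and the twisted, doubly ortho-substituted aroyl group weaken the uncatalysed path, and dry, oxygen-free conditions hold back retro-Claisen cleavage.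

**Step 18**
Reactants: 26 3,7-bis(benzyloxy)-2-{4-(benzyloxy)-3-[(3S)-4-(benzyloxy)-3-methylbutyl]phenyl}-5,6-dimethoxy-4H-chromen-4-one
Product: 27 3,7-dihydroxy-2-{4-hydroxy-3-[(3S)-4-hydroxy-3-methylbutyl]phenyl}-5,6-dimethoxy-4H-chromen-4-one
Conditions: H2 (1 atm), Pd/C, THF/MeOH, rt
Reagents that add atoms: none
Why: Catalytic hydrogenolysis cleaves the two aryl, the enol and the primary alkyl benzyl ethers in one operation, while the methyl ethers, the 4-pyranone and the saturated stereocentre are inert under these mild conditions.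

**Compound list**
1 | methyl (R)-3-hydroxy-2-methylpropanoate | COC(=O)[C@H](C)CO | starting material
2 | methyl (R)-3-(benzyloxy)-2-methylpropanoate | COC(=O)[C@H](C)COCc1ccccc1 | intermediate
3 | (S)-3-(benzyloxy)-2-methylpropan-1-ol | OC[C@H](C)COCc1ccccc1 | intermediate
4 | (R)-1-(benzyloxy)-3-iodo-2-methylpropane | IC[C@H](C)COCc1ccccc1 | intermediate
5 | [(R)-3-(benzyloxy)-2-methylpropyl]triphenylphosphonium iodide | c1ccccc1[P+](c1ccccc1)(c1ccccc1)C[C@H](C)COCc1ccccc1.[I-] | intermediate
6 | 5-bromosalicylaldehyde | O=Cc1cc(Br)ccc1O | starting material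
7 | 2-(benzyloxy)-5-bromobenzaldehyde | O=Cc1cc(Br)ccc1OCc1ccccc1 | intermediate
8 | [(R)-3-(benzyloxy)-2-methylpropylidene]triphenylphosphorane (ylide, not isolated) | c1ccccc1P(c1ccccc1)(c1ccccc1)=C[C@H](C)COCc1ccccc1 | intermediate
9 | 1-(benzyloxy)-2-[(1Z,3S)-4-(benzyloxy)-3-methylbut-1-en-1-yl]-4-bromobenzene | Brc1ccc(OCc2ccccc2)c(/C=C\[C@H](C)COCc2ccccc2)c1 | intermediate
10 | 1-(benzyloxy)-2-[(3S)-4-(benzyloxy)-3-methylbutyl]-4-bromobenzene | Brc1ccc(OCc2ccccc2)c(CC[C@H](C)COCc2ccccc2)c1 | intermediate
11 | benzyloxyacetyl chloride | O=C(Cl)COCc1ccccc1 | starting material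
12 | 2-(benzyloxy)-N-methoxy-N-methylacetamide | CON(C)C(=O)COCc1ccccc1 | intermediate
13 | {4-(benzyloxy)-3-[(3S)-4-(benzyloxy)-3-methylbutyl]phenyl}lithium (not isolated) | [Li]c1ccc(OCc2ccccc2)c(CC[C@H](C)COCc2ccccc2)c1 | intermediate
14 | 2-(benzyloxy)-1-{4-(benzyloxy)-3-[(3S)-4-(benzyloxy)-3-methylbutyl]phenyl}ethan-1-one | O=C(COCc1ccccc1)c1ccc(OCc2ccccc2)c(CC[C@H](C)COCc2ccccc2)c1 | intermediate
15 | 2,3,4-trihydroxybenzaldehyde | O=Cc1ccc(O)c(O)c1O | starting material
16 | 4-(benzyloxy)-2,3-dihydroxybenzaldehyde | O=Cc1ccc(OCc2ccccc2)c(O)c1O | intermediate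
17 | 4-(benzyloxy)-2,3-dimethoxybenzaldehyde | O=Cc1ccc(OCc2ccccc2)c(OC)c1OC | intermediate
18 | methyl 4-(benzyloxy)-2,3-dimethoxybenzoate | COC(=O)c1ccc(OCc2ccccc2)c(OC)c1OC | intermediate
19 | [5-(benzyloxy)-3,4-dimethoxy-2-(methoxycarbonyl)phenyl]magnesium 2,2,6,6-tetramethylpiperidide (LiCl complex, not isolated) | COC(=O)c1c([Mg]N2C(C)(C)CCCC2(C)C)cc(OCc2ccccc2)c(OC)c1OC | intermediate
20 | methyl 4-(benzyloxy)-6-bromo-2,3-dimethoxybenzoate | COC(=O)c1c(Br)cc(OCc2ccccc2)c(OC)c1OC | intermediate
21 | 4-(benzyloxy)-6-bromo-2,3-dimethoxybenzoic acid | OC(=O)c1c(Br)cc(OCc2ccccc2)c(OC)c1OC | intermediate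
22 | 4-(benzyloxy)-6-bromo-2,3-dimethoxybenzoyl chloride | ClC(=O)c1c(Br)cc(OCc2ccccc2)c(OC)c1OC | intermediate
23 | bromomagnesium (Z)-enolate of 14 (chelated, not isolated) | Br[Mg]O/C(=C\OCc1ccccc1)c1ccc(OCc2ccccc2)c(CC[C@H](C)COCc2ccccc2)c1 | intermediate
24 | 1-(2-bromoaryl)-2-benzyloxy-3-aryl-1,3-diketone, key-step precursor, chelated enol tautomer (enol OH on the ring-B side, cis to the ring-A aroyl carbon) | COc1c(OCc2ccccc2)cc(Br)c(C(=O)/C(OCc2ccccc2)=C(\O)c2ccc(OCc3ccccc3)c(CC[C@H](C)COCc3ccccc3)c2)c1OC | intermediate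
25 | caesium diketonate of 24 (not isolated) | COc1c(OCc2ccccc2)cc(Br)c(C(=O)/C(OCc2ccccc2)=C(\[O-])c2ccc(OCc3ccccc3)c(CC[C@H](C)COCc3ccccc3)c2)c1OC.[Cs+] | intermediate
26 | 3,7-bis(benzyloxy)-2-{4-(benzyloxy)-3-[(3S)-4-(benzyloxy)-3-methylbutyl]phenyl}-5,6-dimethoxy-4H-chromen-4-one (tetra-O-benzyl target) | COc1c(OCc2ccccc2)cc2oc(-c3ccc(OCc4ccccc4)c(CC[C@H](C)COCc4ccccc4)c3)c(OCc3ccccc3)c(=O)c2c1OC | intermediate
27 | 3,7-dihydroxy-2-{4-hydroxy-3-[(3S)-4-hydroxy-3-methylbutyl]phenyl}-5,6-dimethoxy-4H-chromen-4-one (CNP0253239.1) | COc1c(O)cc2oc(-c3ccc(O)c(CC[C@H](C)CO)c3)c(O)c(=O)c2c1OC | target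

**Totals**
Total step count: 18.
Longest linear sequence: 10 steps (1, 2, 3, 4, 6, 7, 9, 16, 17, 18). The ring-A branch runs 9 steps to the target (10–18).

**Steps most likely to fail**

1. Step 17. Copper insertion into the hindered, electron-rich C8a–Br bond may be slower than retro-Claisen cleavage of the diketonate or protodebromination.
   - The fallback reshapes the precursor with a better leaving group at C8a.
   - It sets out from 18, whose arylmagnesium 19 is quenched with iodine instead of the bromine donor to give methyl 4-(benzyloxy)-6-iodo-2,3-dimethoxybenzoate F1.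
   - Saponification gives 4-(benzyloxy)-6-iodo-2,3-dimethoxybenzoic acid F2, and oxalyl chloride gives 4-(benzyloxy)-6-iodo-2,3-dimethoxybenzoyl chloride F3.
   - Acylation of enolate 23 as in step 16 gives the iodo diketone F4. Its caesium diketonate F5 should undergo the copper-catalysed closure at a clearly lower temperature, where cleavage is slow.
   - The sequence comes back to the route at 26.

2. Step 16. Attack on the doubly ortho-substituted acyl chloride may be sluggish, or the enolate may be acylated on oxygen.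
   - The fallback replaces acylation by aldol addition and oxidation.
   - It sets out from 22, which LiAlH(Ot-Bu)3 at −78 °C reduces to 4-(benzyloxy)-6-bromo-2,3-dimethoxybenzaldehyde F6.
   - The lithium enolate of 14 F7 (LDA, THF, −78 °C) adds to it to give the β-hydroxy ketone F8 as a mixture of diastereomers.
   - Dess–Martin oxidation removes both new stereocentres and comes back to the route at 24.

3. Step 13. Metalation of the electron-rich ring may be incomplete, may compete at C5 next to the benzyloxy group, or the arylmagnesium may add to the ester.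
   - The fallback replaces deprotonation by C–H borylation.
   - It sets out from 18. Ester-directed iridium-catalysed ortho-borylation ([Ir(OMe)(cod)]2, P[3,5-(CF3)2C6H3]3, B2pin2, octane, 80 °C) gives methyl 4-(benzyloxy)-2,3-dimethoxy-6-(4,4,5,5-tetramethyl-1,3,2-dioxaborolan-2-yl)benzoate F9.
   - CuBr2 in aqueous methanol at 80 °C then turns C–B into C–Br and comes back to the route at 20.

**Further compounds**
F1 | step 17 | methyl 4-(benzyloxy)-6-iodo-2,3-dimethoxybenzoate | COC(=O)c1c(I)cc(OCc2ccccc2)c(OC)c1OC
F2 | step 17 | 4-(benzyloxy)-6-iodo-2,3-dimethoxybenzoic acid | OC(=O)c1c(I)cc(OCc2ccccc2)c(OC)c1OC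
F3 | step 17 | 4-(benzyloxy)-6-iodo-2,3-dimethoxybenzoyl chloride | ClC(=O)c1c(I)cc(OCc2ccccc2)c(OC)c1OC
F4 | step 17 | iodo analogue of 24 (chelated enol tautomer) | COc1c(OCc2ccccc2)cc(I)c(C(=O)/C(OCc2ccccc2)=C(\O)c2ccc(OCc3ccccc3)c(CC[C@H](C)COCc3ccccc3)c2)c1OC
F5 | step 17 | caesium diketonate of F4 | COc1c(OCc2ccccc2)cc(I)c(C(=O)/C(OCc2ccccc2)=C(\[O-])c2ccc(OCc3ccccc3)c(CC[C@H](C)COCc3ccccc3)c2)c1OC.[Cs+]
F6 | step 16 | 4-(benzyloxy)-6-bromo-2,3-dimethoxybenzaldehyde | O=Cc1c(Br)cc(OCc2ccccc2)c(OC)c1OC
F7 | step 16 | lithium (Z)-enolate of 14 | [Li]O/C(=C\OCc1ccccc1)c1ccc(OCc2ccccc2)c(CC[C@H](C)COCc2ccccc2)c1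
F8 | step 16 | β-hydroxy ketone from F6 and F7 (mixture at the two new centres, side chain S) | COc1c(OCc2ccccc2)cc(Br)c(C(O)C(OCc2ccccc2)C(=O)c2ccc(OCc3ccccc3)c(CC[C@H](C)COCc3ccccc3)c2)c1OC
F9 | step 13 | methyl 4-(benzyloxy)-2,3-dimethoxy-6-(4,4,5,5-tetramethyl-1,3,2-dioxaborolan-2-yl)benzoate | COC(=O)c1c(B2OC(C)(C)C(C)(C)O2)cc(OCc2ccccc2)c(OC)c1OC
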